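**Retrosynthetic overview**
1. The target is epicatechin-(4β→8)-epiafzelechin: upper flavan with rings A (phloroglucinol), B (catechol) and C (pyran O1–C2–C3–C4–C4a–C8a); lower flavan with rings D, E, F, taken intact from (−)-epiafzelechin and carried as its 8-carbaldehyde.
2. Ring C is closed last, at C4–C4a: acid opens a temporary trans C3–C4 oxirane (a ring absent from the target), and ring A, already tied to C2 through O1, captures C4 in a 6-endo Friedel–Crafts closure that sets the doubly benzylic stereocentre C4 with inversion and releases 3-OH.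
3. Enabling feature: C4 is benzylic to C8 of ring D, which carries oxygen at both ortho positions (O7 and the ring F oxygen) and at the para position (O5), so the oxirane C4–O bond ionises at low temperature; C4a is the ortho carbon of the 1,3,5-trioxygenated ring A and lies six atoms from C4 (C4a–C8a–O1–C2–C3–C4).
4. Precursor: O1–C2 by Mitsunobu inversion of an anti epoxy alcohol with 3,5-bis(benzyloxy)phenol; the epoxy alcohol by chelation-controlled reduction of a (2R,3S)-chalcone epoxide (Juliá–Colonna); the chalcone by Claisen–Schmidt condensation of the ring D aldehyde with 3,4-bis(benzyloxy)acetophenone (C2 and ring B).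
5. Ring order: rings D, E, F and the arenes A and B are bought; then the temporary oxirane; then ring C (last); then removal of eight benzyl groups.

Key step: step 9

Assumption: (−)-epiafzelechin is taken as a purchasable flavan-3-ol, and the facial sense of poly-L-leucine known for simple chalcones ((2R,3S)-oxirane) is assumed to carry over to chalcone 8.

Abbreviation used in names: "tetra-O-benzylepiafzelechin-8-yl" = (2R,3R)-3,5,7-tris(benzyloxy)-2-[4-(benzyloxy)phenyl]chroman-8-yl.

**Step 1**
Reactants: 1 (−)-epiafzelechin [(2R,3R)-2-(4-hydroxyphenyl)chroman-3,5,7-triol]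
Product: 2 (2R,3R)-5,7-bis(benzyloxy)-2-[4-(benzyloxy)phenyl]chroman-3-ol
Conditions: BnBr (3.3 equiv), K2CO3, DMF, rt
Reagents that add atoms: benzyl bromide, BrCc1ccccc1
Why: Williamson ether synthesis in which K2CO3 deprotonates only the three phenols, so the secondary 3-OH stays free and no stereocentre is touched.

**Step 2**
Reactants: 2 (2R,3R)-5,7-bis(benzyloxy)-2-[4-(benzyloxy)phenyl]chroman-3-ol
Product: 3 (2R,3R)-3,5,7-tris(benzyloxy)-2-[4-(benzyloxy)phenyl]chroman (3,5,7,4'-tetra-O-benzylepiafzelechin)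
Conditions: NaH, BnBr, Bu4NI (cat.), THF/DMF, 0 °C → rt
Reagents that add atoms: benzyl bromide, BrCc1ccccc1
Why: Williamson ether synthesis on the sodium alkoxide protects 3-OH against the organolithium and Mitsunobu steps, and C3 keeps its configuration because its C–O bond is not broken.

**Step 3**
Reactants: 3 (2R,3R)-3,5,7-tris(benzyloxy)-2-[4-(benzyloxy)phenyl]chroman
Product: 4 (2R,3R)-3,5,7-tris(benzyloxy)-2-[4-(benzyloxy)phenyl]-8-bromochroman
Conditions: NBS (1.0 equiv), CH2Cl2, −78 → −40 °C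
Reagents that add atoms: N-bromosuccinimide, O=C1CCC(=O)N1Br
Why: Electrophilic aromatic bromination, in which C8 of ring D (between O7 and the ring oxygen) is the more reactive free position of 5,7-di-O-benzyl flavans toward NBS, so the site of the later interflavan carbon is fixed.

**Step 4**
Reactants: 4 (2R,3R)-3,5,7-tris(benzyloxy)-2-[4-(benzyloxy)phenyl]-8-bromochroman
Product: 6 (2R,3R)-3,5,7-tris(benzyloxy)-2-[4-(benzyloxy)phenyl]chroman-8-carbaldehyde, via 8-lithio-tetra-O-benzylepiafzelechin 5 (not isolated)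
Conditions: n-BuLi, THF, −78 °C; DMF, −78 → 0 °C; H2O
Reagents that add atoms: N,N-dimethylformamide, CN(C)C=O (formyl group of 6); n-butyllithium, CCCC[Li] (lithium of 5)
Why: Bromine–lithium exchange is faster than ether deprotonation at −78 °C, and the doubly ortho-alkoxy-stabilised aryllithium is formylated by DMF (Bouveault aldehyde synthesis).

**Step 5**
Reactants: 6 (2R,3R)-3,5,7-tris(benzyloxy)-2-[4-(benzyloxy)phenyl]chroman-8-carbaldehyde; 7 1-[3,4-bis(benzyloxy)phenyl]ethan-1-one
Product: 8 (E)-1-[3,4-bis(benzyloxy)phenyl]-3-(tetra-O-benzylepiafzelechin-8-yl)prop-2-en-1-one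
Conditions: KOH, EtOH/THF, rt
Reagents that add atoms: none
Why: Claisen–Schmidt condensation of a non-enolisable aldehyde with the methyl ketone should give the conjugated (E)-enone directly, and the benzyl ethers and the flavan stereocentres (no free 4'-OH, hence no quinone-methide epimerisation at C2) are stable to KOH.

**Step 6**
Reactants: 8 (E)-1-[3,4-bis(benzyloxy)phenyl]-3-(tetra-O-benzylepiafzelechin-8-yl)prop-2-en-1-one
Product: 9 [3,4-bis(benzyloxy)phenyl][(2R,3S)-3-(tetra-O-benzylepiafzelechin-8-yl)oxiran-2-yl]methanone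
Conditions: poly-L-leucine, urea–H2O2, DBU, THF, rt
Reagents that add atoms: hydrogen peroxide (used as its urea adduct), OO
Why: Juliá–Colonna epoxidation (Weitz–Scheffer hydroperoxide addition inside the helical peptide) should deliver oxygen to the enone face that gives the (2R,3S)-trans-oxirane under catalyst control, because the flavan stereocentres are remote; these two centres become C3 and C4 of ring C.

**Step 7**
Reactants: 9 [3,4-bis(benzyloxy)phenyl][(2R,3S)-3-(tetra-O-benzylepiafzelechin-8-yl)oxiran-2-yl]methanone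
Product: 10 (S)-[3,4-bis(benzyloxy)phenyl][(2S,3S)-3-(tetra-O-benzylepiafzelechin-8-yl)oxiran-2-yl]methanol (anti, erythro)
Conditions: Zn(BH4)2, Et2O, −40 °C; aq. NaHCO3
Reagents that add atoms: none
Why: Chelation-controlled reduction (Cram chelate model): zinc bridges the carbonyl and oxirane oxygens and hydride adds from the face of the oxirane C–H, which should give the anti epoxy alcohol with the new (S)-carbinol centre, the future C2.

**Step 8**
Reactants: 10 (S)-[3,4-bis(benzyloxy)phenyl][(2S,3S)-3-(tetra-O-benzylepiafzelechin-8-yl)oxiran-2-yl]methanol; 11 3,5-bis(benzyloxy)phenol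
Product: 12 (2R,3S)-2-{(R)-[3,4-bis(benzyloxy)phenyl][3,5-bis(benzyloxy)phenoxy]methyl}-3-(tetra-O-benzylepiafzelechin-8-yl)oxirane
Conditions: PPh3, DIAD, toluene, −20 → 0 °C; filtration through Et3N-deactivated silica
Reagents that add atoms: none
Why: Mitsunobu etherification, in which the phenol displaces the activated benzylic oxygen in the SN2 sense and inverts the carbinol to the (R)-aryl ether (O1–C2); the neighbouring oxirane oxygen, the non-polar solvent and the low temperature disfavour ionisation, and the oxirane survives the neutral conditions.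

**Step 9**
Reactants: 12 (2R,3S)-2-{(R)-[3,4-bis(benzyloxy)phenyl][3,5-bis(benzyloxy)phenoxy]methyl}-3-(tetra-O-benzylepiafzelechin-8-yl)oxirane
Product: 14 5,7,3',4'-tetra-O-benzylepicatechin-(4β→8)-3,5,7,4'-tetra-O-benzylepiafzelechin (upper 3-OH free; upper unit 2R,3R,4R), via benzylic carbenium tosylate 13 (not isolated)
Conditions: TsOH·H2O (5 mol%), HFIP/CH2Cl2 (1:4), −40 → 0 °C; Et3N
Reagents that add atoms: none
Why: Protonation in the hydrogen-bond-donor medium opens the oxirane at C4, whose C–O bond is benzylic to C8 of the 2,4,6-trioxygenated ring D, to the hydroxy carbenium ion pair 13, and the ortho carbon C4a of ring A, held six atoms away through O1–C2–C3, should capture it before a 1,2-hydride shift can compete. The closest known reaction type is the Brønsted-acid-catalysed intramolecular Friedel–Crafts epoxy–arene cyclization of 3-aryl glycidyl aryl ethers to trans-4-arylchroman-3-ols. Ring C closes in the 6-endo mode at the oxirane (C4–C4a bond; the 5-exo attack at C3 has no benzylic stabilisation), and the two ortho positions of ring A are equivalent, so only one regioisomer can form. C4 is set with inversion, anti to the departing oxirane oxygen, and the same 3,4-trans result is expected even through a fully opened cation, because in the chair-like closure the C2 aryl group is equatorial, the cis C3 oxygen is therefore axial, and the peri 5-benzyloxy group of ring A forces the ring D substituent at C4 quasi-axial and anti to it; C2 and C3 are carried over unchanged from 12. The step needs selectivity for ring A over ring B (which could close a five-membered indane) and for oxirane ionisation over ionisation of the C2–O1 benzylic ether: C4a has three oxygen donors ortho or para to it against one para donor for the competing carbon of ring B, and the trioxygenated benzylic oxirane ionises at a temperature at which the ether should be inert.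

**Step 10**
Reactants: 14 5,7,3',4'-tetra-O-benzylepicatechin-(4β→8)-3,5,7,4'-tetra-O-benzylepiafzelechin
Product: 15 epicatechin-(4β→8)-epiafzelechin (CNP0299023.1)
Conditions: H2 (1 atm), Pd(OH)2/C, THF/MeOH, rt
Reagents that add atoms: none
Why: Catalytic hydrogenolysis removes the eight O-benzyl groups under neutral conditions, under which the acid-labile C4–C8 interflavan bond, the benzylic C2–O1 bonds and all five stereocentres are expected to survive, as in the debenzylation of perbenzylated procyanidins.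

**Compound list**
1 | (−)-epiafzelechin, (2R,3R)-2-(4-hydroxyphenyl)chroman-3,5,7-triol | Oc1ccc(cc1)[C@H]1Oc2cc(O)cc(O)c2C[C@H]1O | starting material
2 | (2R,3R)-5,7-bis(benzyloxy)-2-[4-(benzyloxy)phenyl]chroman-3-ol | c1ccccc1COc1ccc(cc1)[C@H]1Oc2cc(OCc3ccccc3)cc(OCc3ccccc3)c2C[C@H]1O | intermediate
3 | (2R,3R)-3,5,7-tris(benzyloxy)-2-[4-(benzyloxy)phenyl]chroman | c1ccccc1COc1ccc(cc1)[C@H]1Oc2cc(OCc3ccccc3)cc(OCc3ccccc3)c2C[C@H]1OCc1ccccc1 | intermediate
4 | (2R,3R)-3,5,7-tris(benzyloxy)-2-[4-(benzyloxy)phenyl]-8-bromochroman | c1ccccc1COc1ccc(cc1)[C@H]1Oc2c(Br)c(OCc3ccccc3)cc(OCc3ccccc3)c2C[C@H]1OCc1ccccc1 | intermediate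
5 | 8-lithio-tetra-O-benzylepiafzelechin (aryllithium at C8 of ring D) | c1ccccc1COc1ccc(cc1)[C@H]1Oc2c([Li])c(OCc3ccccc3)cc(OCc3ccccc3)c2C[C@H]1OCc1ccccc1 | intermediate (not isolated)
6 | (2R,3R)-3,5,7-tris(benzyloxy)-2-[4-(benzyloxy)phenyl]chroman-8-carbaldehyde | c1ccccc1COc1ccc(cc1)[C@H]1Oc2c(C=O)c(OCc3ccccc3)cc(OCc3ccccc3)c2C[C@H]1OCc1ccccc1 | intermediate
7 | 1-[3,4-bis(benzyloxy)phenyl]ethan-1-one | CC(=O)c1ccc(OCc2ccccc2)c(OCc2ccccc2)c1 | starting material
8 | (E)-1-[3,4-bis(benzyloxy)phenyl]-3-(tetra-O-benzylepiafzelechin-8-yl)prop-2-en-1-one | c1ccccc1COc1ccc(cc1)[C@H]1Oc2c(/C=C/C(=O)c3ccc(OCc4ccccc4)c(OCc4ccccc4)c3)c(OCc3ccccc3)cc(OCc3ccccc3)c2C[C@H]1OCc1ccccc1 | intermediate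
9 | [3,4-bis(benzyloxy)phenyl][(2R,3S)-3-(tetra-O-benzylepiafzelechin-8-yl)oxiran-2-yl]methanone | c1ccccc1COc1ccc(cc1)[C@H]1Oc2c([C@@H]3O[C@H]3C(=O)c3ccc(OCc4ccccc4)c(OCc4ccccc4)c3)c(OCc3ccccc3)cc(OCc3ccccc3)c2C[C@H]1OCc1ccccc1 | intermediate
10 | (S)-[3,4-bis(benzyloxy)phenyl][(2S,3S)-3-(tetra-O-benzylepiafzelechin-8-yl)oxiran-2-yl]methanol (anti epoxy alcohol) | c1ccccc1COc1ccc(cc1)[C@H]1Oc2c([C@@H]3O[C@H]3[C@@H](O)c3ccc(OCc4ccccc4)c(OCc4ccccc4)c3)c(OCc3ccccc3)cc(OCc3ccccc3)c2C[C@H]1OCc1ccccc1 | intermediate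
11 | 3,5-bis(benzyloxy)phenol | Oc1cc(OCc2ccccc2)cc(OCc2ccccc2)c1 | starting material
12 | (2R,3S)-2-{(R)-[3,4-bis(benzyloxy)phenyl][3,5-bis(benzyloxy)phenoxy]methyl}-3-(tetra-O-benzylepiafzelechin-8-yl)oxirane | c1ccccc1COc1ccc(cc1)[C@H]1Oc2c([C@@H]3O[C@H]3[C@H](Oc3cc(OCc4ccccc4)cc(OCc4ccccc4)c3)c3ccc(OCc4ccccc4)c(OCc4ccccc4)c3)c(OCc3ccccc3)cc(OCc3ccccc3)c2C[C@H]1OCc1ccccc1 | intermediate
13 | hydroxy carbenium ion from C4–O cleavage of 12 (cation at C4, free 3-OH), tosylate ion pair | c1ccccc1COc1ccc(cc1)[C@H]1Oc2c([CH+][C@@H](O)[C@H](Oc3cc(OCc4ccccc4)cc(OCc4ccccc4)c3)c3ccc(OCc4ccccc4)c(OCc4ccccc4)c3)c(OCc3ccccc3)cc(OCc3ccccc3)c2C[C@H]1OCc1ccccc1.Cc1ccc(cc1)S([O-])(=O)=O | intermediate (not isolated)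
14 | 5,7,3',4'-tetra-O-benzylepicatechin-(4β→8)-3,5,7,4'-tetra-O-benzylepiafzelechin (upper 2R,3R,4R with free 3-OH; lower 2R,3R) | c1ccccc1COc1ccc(cc1)[C@H]1Oc2c([C@H]3c4c(OCc5ccccc5)cc(OCc5ccccc5)cc4O[C@H](c4ccc(OCc5ccccc5)c(OCc5ccccc5)c4)[C@@H]3O)c(OCc3ccccc3)cc(OCc3ccccc3)c2C[C@H]1OCc1ccccc1 | intermediate
15 | epicatechin-(4β→8)-epiafzelechin, CNP0299023.1 | Oc1ccc([C@H]2Oc3c(c(O)cc(O)c3[C@H]3c4c(O)cc(O)cc4O[C@H](c4ccc(O)c(O)c4)[C@@H]3O)C[C@H]2O)cc1 | target

**Step count and risks**
Total step count: 10. Longest linear sequence: 10 steps (1 → 15).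

Steps most likely to fail:

Step 8. Risk: the activated p-alkoxybenzylic carbinol ionises during the Mitsunobu reaction, which would scramble C2, alkylate the phenol on carbon or open the oxirane. Fallback: the C2–O1 bond is made at oxygen, so that C2 is never a leaving-group carbon. Setting out from 9, reagent-controlled CBS reduction with the (R)-configured oxazaborolidine and BH3·SMe2, chosen to override chelation and deliver the (R)-carbinol, should give the syn epoxy alcohol (R)-[3,4-bis(benzyloxy)phenyl][(2S,3S)-3-(tetra-O-benzylepiafzelechin-8-yl)oxiran-2-yl]methanol F1. Its sodium alkoxide (NaH, toluene, 0 °C) is then O-arylated with [3,5-bis(benzyloxy)phenyl](2,4,6-trimethoxyphenyl)iodonium 4-methylbenzenesulfonate F2, made in one pot from 1,3-bis(benzyloxy)-5-iodobenzene with mCPBA and TsOH·H2O followed by 1,3,5-trimethoxybenzene. This metal-free ligand coupling on iodine keeps the carbinol configuration and transfers only the less electron-rich aryl group, and it returns to the route at 12.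

Step 9. Risk: the carbenium ion undergoes a 1,2-hydride shift (Meinwald rearrangement to the C3 ketone), closes onto ring B to an indane, or the acid ionises the C2–O1 ether. Fallback: the cationic closure is replaced by an anionic one. Setting out from 10, the Mitsunobu reaction of step 8 is run with 2-bromo-3,5-bis(benzyloxy)phenol F3 (NBS bromination of 11, ortho isomer separated) to give the bromo ether (2R,3S)-2-{(R)-[3,4-bis(benzyloxy)phenyl][2-bromo-3,5-bis(benzyloxy)phenoxy]methyl}-3-(tetra-O-benzylepiafzelechin-8-yl)oxirane F4. Bromine–lithium exchange (t-BuLi, THF, −78 °C) followed by BF3·OEt2 lets the ring A aryllithium open the oxirane at the benzylic C4 with inversion in the 6-endo mode, which returns to the route at 14.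

Step 6. Risk: peroxide transfer inside the peptide helix is slow for the di-ortho-substituted, donor-deactivated enone, and the uncatalysed Weitz–Scheffer background erodes facial selectivity. Fallback: the oxirane is made at the enal stage by iminium catalysis. Setting out from 6, Wittig olefination with (triphenylphosphoranylidene)acetaldehyde gives (E)-3-(tetra-O-benzylepiafzelechin-8-yl)prop-2-enal F5. Epoxidation with H2O2 and (R)-α,α-bis[3,5-bis(trifluoromethyl)phenyl]prolinol trimethylsilyl ether (10 mol%, CH2Cl2) should give (2R,3S)-3-(tetra-O-benzylepiafzelechin-8-yl)oxirane-2-carbaldehyde F6, by analogy with cinnamaldehyde. Addition of 3,4-bis(benzyloxy)phenylmagnesium bromide (from 4-bromo-1,2-bis(benzyloxy)benzene) gives the carbinol mixture [3,4-bis(benzyloxy)phenyl][(2S,3S)-3-(tetra-O-benzylepiafzelechin-8-yl)oxiran-2-yl]methanol F7 (both carbinol epimers), and Dess–Martin oxidation buffered with NaHCO3 returns to the route at 9.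

**Further compounds**
F1 | step 8 | (R)-[3,4-bis(benzyloxy)phenyl][(2S,3S)-3-(tetra-O-benzylepiafzelechin-8-yl)oxiran-2-yl]methanol (syn epimer of 10) | c1ccccc1COc1ccc(cc1)[C@H]1Oc2c([C@@H]3O[C@H]3[C@H](O)c3ccc(OCc4ccccc4)c(OCc4ccccc4)c3)c(OCc3ccccc3)cc(OCc3ccccc3)c2C[C@H]1OCc1ccccc1
F2 | step 8 | [3,5-bis(benzyloxy)phenyl](2,4,6-trimethoxyphenyl)iodonium 4-methylbenzenesulfonate | COc1cc(OC)c([I+]c2cc(OCc3ccccc3)cc(OCc3ccccc3)c2)c(OC)c1.Cc1ccc(cc1)S([O-])(=O)=O
F3 | step 9 | 2-bromo-3,5-bis(benzyloxy)phenol | Oc1cc(OCc2ccccc2)cc(OCc2ccccc2)c1Br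
F4 | step 9 | (2R,3S)-2-{(R)-[3,4-bis(benzyloxy)phenyl][2-bromo-3,5-bis(benzyloxy)phenoxy]methyl}-3-(tetra-O-benzylepiafzelechin-8-yl)oxirane | c1ccccc1COc1ccc(cc1)[C@H]1Oc2c([C@@H]3O[C@H]3[C@H](Oc3cc(OCc4ccccc4)cc(OCc4ccccc4)c3Br)c3ccc(OCc4ccccc4)c(OCc4ccccc4)c3)c(OCc3ccccc3)cc(OCc3ccccc3)c2C[C@H]1OCc1ccccc1
F5 | step 6 | (E)-3-(tetra-O-benzylepiafzelechin-8-yl)prop-2-enal | c1ccccc1COc1ccc(cc1)[C@H]1Oc2c(/C=C/C=O)c(OCc3ccccc3)cc(OCc3ccccc3)c2C[C@H]1OCc1ccccc1
F6 | step 6 | (2R,3S)-3-(tetra-O-benzylepiafzelechin-8-yl)oxirane-2-carbaldehyde | c1ccccc1COc1ccc(cc1)[C@H]1Oc2c([C@@H]3O[C@H]3C=O)c(OCc3ccccc3)cc(OCc3ccccc3)c2C[C@H]1OCc1ccccc1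
F7 | step 6 | [3,4-bis(benzyloxy)phenyl][(2S,3S)-3-(tetra-O-benzylepiafzelechin-8-yl)oxiran-2-yl]methanol, both carbinol epimers | c1ccccc1COc1ccc(cc1)[C@H]1Oc2c([C@@H]3O[C@H]3C(O)c3ccc(OCc4ccccc4)c(OCc4ccccc4)c3)c(OCc3ccccc3)cc(OCc3ccccc3)c2C[C@H]1OCc1ccccc1
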